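**Retrosynthetic overview**
1. Endgame: one global hydrogenolysis of an octadeca-O-benzyl, 8-bromo-capped trimer. The two interflavan bonds (C4 of the upper unit to C8 of the lower unit, both 4β) are made from the bottom up by two Lewis-acid couplings of C4-alkoxy electrophiles.
2. All three flavan units, and so six of the eight stereocentres, come from one monomer, penta-O-benzyl-(−)-epigallocatechin. Its C2 and C3 are set together by a dynamic kinetic resolution hydrogenation of the racemic flavan-3-one.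
3. Ring C of the monomer is closed in one operation from a C-silyl dithiane (C3–C4–ring A) and the B-ring aldehyde. C3 attacks the aldehyde carbon (C2–C3), and the aldehyde oxygen then displaces fluoride at C8a (O1–C8a).
4. Enabling feature: in ring A the oxygen-bearing carbons C5, C7 and C8a are mutually meta, so ring A maps onto a 2,4,6-trifluorophenyl group whose C–F bonds are SNAr sites. C3 of ring C is a carbinol carbon between C2 and C4, so it can travel as a dithiane-masked ketone that is nucleophilic in the key step and later makes C2–H epimerisable.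
5. Ring order: rings A, B and the galloyl ring are bought, and ring C of the monomer is formed in step 2. No ring is formed after that, because the three monomers are only joined.

Key step: step 2

Assumption: the sense of induction in step 5 is assigned by analogy with 2-arylcycloalkanones; if a test run gives the (2S,3S) alcohol, the mirror-image catalyst is used and nothing else changes.
Assumption: 3,4,5-tris(benzyloxy)benzaldehyde and 3,4,5-tris(benzyloxy)benzoic acid are taken as catalogue compounds.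

Step 1
Reactants: 1 2-(trimethylsilyl)-1,3-dithiane; 2 2,4,6-trifluorobenzyl bromide
Product: 4 2-(2,4,6-trifluorobenzyl)-2-(trimethylsilyl)-1,3-dithiane, via 2-lithio-2-(trimethylsilyl)-1,3-dithiane 3 (not isolated)
Conditions: n-BuLi, THF, −78 → −20 °C; then 2, −78 °C → rt
Reagents that add atoms: none
Why: Corey–Seebach alkylation, in which the sulfur- and silicon-stabilised carbanion 3 displaces bromide from the primary, electron-poor (hence stable) benzylic bromide by SN2 faster than it can abstract an aryl proton; no stereocentre is formed.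

Step 2
Reactants: 4 2-(2,4,6-trifluorobenzyl)-2-(trimethylsilyl)-1,3-dithiane; 5 3,4,5-tris(benzyloxy)benzaldehyde
Product: 7 rac-5,7-difluoro-2-[3,4,5-tris(benzyloxy)phenyl]spiro[chromane-3,2'-[1,3]dithiane], via caesium alkoxide adduct 6 (not isolated)
Conditions: CsF (0.2 equiv), 18-crown-6 (0.2 equiv), 4 Å MS, THF–DMPU, 0 → 55 °C, argon sweep
Reagents that add atoms: none
Why: Proposed new method: catalytic fluoride attacks the C–SiMe3 bond of 4 and hands the dithiane-stabilised C3 carbanion to the carbonyl carbon of 5 (C2–C3 bond), and the resulting C2 alkoxide 6 displaces one of the two equivalent ortho fluorides of the 2,4,6-trifluorophenyl ring (O1–C8a bond), so that the fluoride expelled at C8a restarts the cycle and silicon leaves as volatile Me3SiF. The closest known reaction types are the fluoride-induced carbodesilylative addition of 2-silyl-1,3-dithianes to aldehydes and the alkoxide SNAr on 1,3,5-trifluorobenzene-type rings, and their coupling into one fluoride-relay annulation is the new element. The pyran ring closes by a 6-exo-trig addition–elimination through a Meisenheimer complex, helped by the gem-disubstituent effect of the spiro dithiane at C3. The single new stereocentre C2 is deliberately left uncontrolled (racemate), because it becomes epimerisable after step 4 and is corrected in step 5. The step needs carbonyl addition to outrun proton abstraction and O-arylation to outrun every other ring closure: no stoichiometric base is present, 5 cannot enolise, product 7 has no acidic C–H that could quench 6, the C3 carbanion could only close a four-membered ring, and the para fluoride is out of reach of the tethered alkoxide.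

Step 3
Reactants: 7 rac-5,7-difluoro-2-[3,4,5-tris(benzyloxy)phenyl]spiro[chromane-3,2'-[1,3]dithiane]
Product: 8 rac-5,7-bis(benzyloxy)-2-[3,4,5-tris(benzyloxy)phenyl]spiro[chromane-3,2'-[1,3]dithiane]
Conditions: BnOH (6 equiv), NaH (5 equiv), NMP, 110 °C
Reagents that add atoms: benzyl alcohol, OCc1ccccc1
Why: Twofold SNAr (the 1,3,5-trifluorobenzene-as-phloroglucinol tactic), in which C5–F and C7–F are meta to each other and to O1 so that no oxygen lone pair enriches the carbons under attack, 7 carries no base-labile group, and exhaustive substitution removes any regiochemical question.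

Step 4
Reactants: 8 rac-5,7-bis(benzyloxy)-2-[3,4,5-tris(benzyloxy)phenyl]spiro[chromane-3,2'-[1,3]dithiane]
Product: 9 rac-5,7-bis(benzyloxy)-2-[3,4,5-tris(benzyloxy)phenyl]chroman-3-one
Conditions: MeI (excess), CaCO3, MeCN–H2O 9:1, 45 °C, argon
Reagents that add atoms: water, O
Why: Alkylative (non-oxidative) dithiane hydrolysis, in which S-methylation turns sulfur into a leaving group and water delivers the C3 ketone without touching the oxidation-prone benzyloxyarenes; C2 stays racemic, which is what step 5 requires.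

Step 5
Reactants: 9 rac-5,7-bis(benzyloxy)-2-[3,4,5-tris(benzyloxy)phenyl]chroman-3-one
Product: 10 (2R,3R)-5,7-bis(benzyloxy)-2-[3,4,5-tris(benzyloxy)phenyl]chroman-3-ol (penta-O-benzyl-(−)-epigallocatechin)
Conditions: H2 (50 bar), RuCl2[(S)-BINAP][(R,R)-DPEN] (1 mol %), KOt-Bu (0.2 equiv), i-PrOH–toluene, 25 °C, degassed
Reagents that add atoms: none
Why: Noyori asymmetric hydrogenation under dynamic kinetic resolution, as known for racemic 2-aryl- and 2-aryloxycycloalkanones: KOt-Bu interconverts the C2 epimers through the enolate, the catalyst should reduce only the (2R)-ketone, and hydride arrives anti to the C2 aryl group, so that both enantiomers of 9 funnel into the 2,3-cis (2R,3R) alcohol.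

Step 6
Reactants: 10 penta-O-benzyl-(−)-epigallocatechin; 11 3,4,5-tris(benzyloxy)benzoic acid
Product: 12 penta-O-benzyl-(−)-epigallocatechin 3-O-[3,4,5-tris(benzyloxy)benzoate]
Conditions: DCC, DMAP, CH2Cl2, 0 °C → rt
Reagents that add atoms: none
Why: Steglich esterification acylates the only free hydroxyl group without breaking the C3–O bond, so C3 keeps its configuration.

Step 7
Reactants: 12 penta-O-benzyl-(−)-epigallocatechin 3-O-[3,4,5-tris(benzyloxy)benzoate]
Product: 13 (2R,3R,4S)-4-(2-ethoxyethoxy) derivative of 12 (4β-alkoxy and 3,4-trans)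
Conditions: DDQ (2 equiv), 2-ethoxyethanol, CH2Cl2, rt
Reagents that add atoms: 2-ethoxyethanol, CCOCCO
Why: DDQ benzylic oxidation, in which hydride abstraction at C4 gives a cation stabilised by the 5,7-dialkoxy A ring and the alcohol traps it on the β face, anti to the cis-disposed 2-aryl and 3-acyloxy groups.

Step 8
Reactants: 13 (2R,3R,4S)-4-(2-ethoxyethoxy) derivative of 12; 10 penta-O-benzyl-(−)-epigallocatechin (3 equiv, excess recovered)
Product: 14 [penta-O-benzyl-epigallocatechin 3-O-(tri-O-benzylgallate)]-(4β→8)-[penta-O-benzyl-epigallocatechin]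
Conditions: TMSOTf (0.2 equiv), CH2Cl2, −78 → −40 °C; Et3N quench
Reagents that add atoms: none
Why: Lewis-acid-catalysed flavan-4-yl cation/arene coupling (Friedel–Crafts type), in which the 3-O-galloyl carbonyl shields the α face of the C4 cation (neighbouring-group participation) so that C8 of 10, the most nucleophilic A-ring carbon, attacks from the β face and sets C4 as 3,4-trans (4β), while the excess of 10 suppresses self-condensation of 13.

Step 9
Reactants: 10 penta-O-benzyl-(−)-epigallocatechin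
Product: 15 (2R,3R)-8-bromo-5,7-bis(benzyloxy)-2-[3,4,5-tris(benzyloxy)phenyl]chroman-3-ol
Conditions: NBS (1.0 equiv), CH2Cl2, −78 → 0 °C
Reagents that add atoms: N-bromosuccinimide, O=C1CCC(=O)N1Br
Why: Electrophilic aromatic bromination goes to C8, the most electron-rich position of the phloroglucinol-type A ring, and caps the site at which this unit could otherwise self-condense.

Step 10
Reactants: 15 (2R,3R)-8-bromo-5,7-bis(benzyloxy)-2-[3,4,5-tris(benzyloxy)phenyl]chroman-3-ol
Product: 16 (2R,3R,4S)-8-bromo-5,7-bis(benzyloxy)-4-(2-ethoxyethoxy)-2-[3,4,5-tris(benzyloxy)phenyl]chroman-3-ol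
Conditions: DDQ (2 equiv), 2-ethoxyethanol, CH2Cl2, rt
Reagents that add atoms: 2-ethoxyethanol, CCOCCO
Why: The same DDQ benzylic oxidation as in step 7, with the alcohol adding to the C4 cation on the β face, anti to the 2-aryl and 3-hydroxy groups, and with the free 3-OH tolerated.

Step 11
Reactants: 14 protected lower dimer; 16 (2R,3R,4S)-8-bromo-4-(2-ethoxyethoxy) electrophile (1.2 equiv)
Product: 17 [8-bromo-penta-O-benzyl-epigallocatechin]-(4β→8)-[penta-O-benzyl-epigallocatechin 3-O-(tri-O-benzylgallate)]-(4β→8)-[penta-O-benzyl-epigallocatechin]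
Conditions: TMSOTf (0.3 equiv), CH2Cl2, −78 → −30 °C; Et3N quench
Reagents that add atoms: none
Why: The same flavan-4-yl cation/arene coupling, in which the cation from 16 is attacked on its β face, anti to the cis 2-aryl and 3-hydroxy groups, by the only free C8 of 14 (that of the galloylated unit), which sets the last stereocentre as 4β, and the C8 bromine of 16 blocks its self-condensation so that near-equimolar amounts suffice.

Step 12
Reactants: 17 protected trimer
Product: 18 epigallocatechin-(4β→8)-epigallocatechin 3-O-gallate-(4β→8)-epigallocatechin (CNP0278699.1)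
Conditions: H2 (1 atm), Pd(OH)2/C, Et3N (1.1 equiv), THF–MeOH–H2O, rt; filtration under argon, lyophilisation
Reagents that add atoms: none
Why: Catalytic hydrogenolysis cleaves all eighteen benzyl ethers and the aryl bromide under buffered conditions that leave the gallate ester, the acid-labile interflavan bonds and all eight stereocentres untouched.

**Compound list**
1 | 2-(trimethylsilyl)-1,3-dithiane | C[Si](C)(C)C1SCCCS1 | starting material
2 | 2,4,6-trifluorobenzyl bromide | Fc1cc(F)c(CBr)c(F)c1 | starting material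
3 | 2-lithio-2-(trimethylsilyl)-1,3-dithiane | [Li]C1([Si](C)(C)C)SCCCS1 | intermediate
4 | 2-(2,4,6-trifluorobenzyl)-2-(trimethylsilyl)-1,3-dithiane | C[Si](C)(C)C1(Cc2c(F)cc(F)cc2F)SCCCS1 | intermediate
5 | 3,4,5-tris(benzyloxy)benzaldehyde | O=Cc1cc(OCc9ccccc9)c(OCc9ccccc9)c(OCc9ccccc9)c1 | starting material
6 | caesium rac-[2-(2,4,6-trifluorobenzyl)-1,3-dithian-2-yl][3,4,5-tris(benzyloxy)phenyl]methanolate | [Cs+].[O-]C(c1cc(OCc9ccccc9)c(OCc9ccccc9)c(OCc9ccccc9)c1)C1(Cc2c(F)cc(F)cc2F)SCCCS1 | intermediate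
7 | rac-5,7-difluoro-2-[3,4,5-tris(benzyloxy)phenyl]spiro[chromane-3,2'-[1,3]dithiane] | Fc1cc(F)c2CC3(SCCCS3)C(c3cc(OCc9ccccc9)c(OCc9ccccc9)c(OCc9ccccc9)c3)Oc2c1 | intermediate
8 | rac-5,7-bis(benzyloxy)-2-[3,4,5-tris(benzyloxy)phenyl]spiro[chromane-3,2'-[1,3]dithiane] | c9ccccc9COc1cc(OCc9ccccc9)c2CC3(SCCCS3)C(c3cc(OCc9ccccc9)c(OCc9ccccc9)c(OCc9ccccc9)c3)Oc2c1 | intermediate
9 | rac-5,7-bis(benzyloxy)-2-[3,4,5-tris(benzyloxy)phenyl]chroman-3-one | O=C1Cc2c(OCc9ccccc9)cc(OCc9ccccc9)cc2OC1c1cc(OCc9ccccc9)c(OCc9ccccc9)c(OCc9ccccc9)c1 | intermediate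
10 | (2R,3R)-5,7-bis(benzyloxy)-2-[3,4,5-tris(benzyloxy)phenyl]chroman-3-ol (2,3-cis; penta-O-benzyl-(−)-epigallocatechin) | O[C@@H]1Cc2c(OCc9ccccc9)cc(OCc9ccccc9)cc2O[C@@H]1c1cc(OCc9ccccc9)c(OCc9ccccc9)c(OCc9ccccc9)c1 | intermediate
11 | 3,4,5-tris(benzyloxy)benzoic acid | OC(=O)c1cc(OCc9ccccc9)c(OCc9ccccc9)c(OCc9ccccc9)c1 | starting material
12 | (2R,3R)-penta-O-benzyl-epigallocatechin 3-O-[3,4,5-tris(benzyloxy)benzoate] | O=C(O[C@@H]1Cc2c(OCc9ccccc9)cc(OCc9ccccc9)cc2O[C@@H]1c1cc(OCc9ccccc9)c(OCc9ccccc9)c(OCc9ccccc9)c1)c1cc(OCc9ccccc9)c(OCc9ccccc9)c(OCc9ccccc9)c1 | intermediate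
13 | (2R,3R,4S)-4-(2-ethoxyethoxy) derivative of 12 (4β, 3,4-trans) | O=C(O[C@@H]1[C@@H](OCCOCC)c2c(OCc9ccccc9)cc(OCc9ccccc9)cc2O[C@@H]1c1cc(OCc9ccccc9)c(OCc9ccccc9)c(OCc9ccccc9)c1)c1cc(OCc9ccccc9)c(OCc9ccccc9)c(OCc9ccccc9)c1 | intermediate
14 | [penta-O-benzyl-epigallocatechin 3-O-(tri-O-benzylgallate)]-(4β→8)-[penta-O-benzyl-epigallocatechin] | O=C(O[C@@H]1[C@@H](c2c(OCc9ccccc9)cc(OCc9ccccc9)c3c2O[C@H](c2cc(OCc9ccccc9)c(OCc9ccccc9)c(OCc9ccccc9)c2)[C@H](O)C3)c2c(OCc9ccccc9)cc(OCc9ccccc9)cc2O[C@@H]1c1cc(OCc9ccccc9)c(OCc9ccccc9)c(OCc9ccccc9)c1)c1cc(OCc9ccccc9)c(OCc9ccccc9)c(OCc9ccccc9)c1 | intermediate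
15 | (2R,3R)-8-bromo-5,7-bis(benzyloxy)-2-[3,4,5-tris(benzyloxy)phenyl]chroman-3-ol | O[C@@H]1Cc2c(OCc9ccccc9)cc(OCc9ccccc9)c(Br)c2O[C@@H]1c1cc(OCc9ccccc9)c(OCc9ccccc9)c(OCc9ccccc9)c1 | intermediate
16 | (2R,3R,4S)-8-bromo-5,7-bis(benzyloxy)-4-(2-ethoxyethoxy)-2-[3,4,5-tris(benzyloxy)phenyl]chroman-3-ol (4β) | O[C@@H]1[C@@H](OCCOCC)c2c(OCc9ccccc9)cc(OCc9ccccc9)c(Br)c2O[C@@H]1c1cc(OCc9ccccc9)c(OCc9ccccc9)c(OCc9ccccc9)c1 | intermediate
17 | [8-bromo-penta-O-benzyl-epigallocatechin]-(4β→8)-[penta-O-benzyl-epigallocatechin 3-O-(tri-O-benzylgallate)]-(4β→8)-[penta-O-benzyl-epigallocatechin] | O=C(O[C@@H]1[C@@H](c2c(OCc9ccccc9)cc(OCc9ccccc9)c3c2O[C@H](c2cc(OCc9ccccc9)c(OCc9ccccc9)c(OCc9ccccc9)c2)[C@H](O)C3)c2c(OCc9ccccc9)cc(OCc9ccccc9)c([C@H]3c4c(OCc9ccccc9)cc(OCc9ccccc9)c(Br)c4O[C@H](c4cc(OCc9ccccc9)c(OCc9ccccc9)c(OCc9ccccc9)c4)[C@@H]3O)c2O[C@@H]1c1cc(OCc9ccccc9)c(OCc9ccccc9)c(OCc9ccccc9)c1)c1cc(OCc9ccccc9)c(OCc9ccccc9)c(OCc9ccccc9)c1 | intermediate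
18 | epigallocatechin-(4β→8)-epigallocatechin 3-O-gallate-(4β→8)-epigallocatechin (CNP0278699.1) | O=C(O[C@@H]1[C@@H](c2c(O)cc(O)c3c2O[C@H](c2cc(O)c(O)c(O)c2)[C@H](O)C3)c2c(O)cc(O)c([C@H]3c4c(O)cc(O)cc4O[C@H](c4cc(O)c(O)c(O)c4)[C@@H]3O)c2O[C@@H]1c1cc(O)c(O)c(O)c1)c1cc(O)c(O)c(O)c1 | target

**Step count**
Total step count: 12.
Longest linear sequence: 10 (steps 1–8, 11, 12).

**Steps most likely to fail**

Step 2. The carbanion equivalent may be protonated before it reaches the aldehyde (protodesilylation). The fluoride chain may stall if ring closure is too slow at the chosen temperature. The acidic aryl C–H bonds between the fluorines may be deprotonated, with loss of fluoride.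
Fallback (known chemistry; sets out from 5 and 2, returns at 7): 2-lithio-1,3-dithiane (1,3-dithiane, n-BuLi) is added to 5 in a Corey–Seebach reaction to give rac-(1,3-dithian-2-yl)[3,4,5-tris(benzyloxy)phenyl]methanol F1. Double deprotonation of F1 (2 equiv n-BuLi, THF, −30 °C) and C-alkylation of the dianion with 2 gives rac-[2-(2,4,6-trifluorobenzyl)-1,3-dithian-2-yl][3,4,5-tris(benzyloxy)phenyl]methanol F2. F2 is cyclised in a separate flask with NaH in DMF (intramolecular alkoxide SNAr) to 7. The order of bond construction changes, with C3–C4 made after C2–C3, and no silicon/fluoride relay is needed.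

Step 5. Epimerisation at C2 may be slower than reduction, which would turn the dynamic resolution into a simple kinetic one. Other risks are poor facial discrimination by the catalyst and catalyst poisoning by sulfur traces from step 4.
Fallback (sets out from 9, returns at 10): L-Selectride/LiBr in THF at −78 °C reduces 9 anti to the C2 aryl group to the racemic cis alcohol, that is 10 together with its mirror image (2S,3S)-5,7-bis(benzyloxy)-2-[3,4,5-tris(benzyloxy)phenyl]chroman-3-ol F3. Steglich esterification of the racemate with (S)-2-methoxy-2-phenylacetic acid gives the (S)-O-methylmandelate of 10 F4 and the (S)-O-methylmandelate of the mirror-image alcohol F5, which are separated by crystallisation or chromatography. Methanolysis of F4 (K2CO3, MeOH–THF) gives 10. F5 is methanolysed to F3, which is re-oxidised with Dess–Martin periodinane to 9 and recycled.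

Step 11. Attack at the C6 positions of the dimer may compete. The large nucleophile may react slowly, and the interflavan bond already present may be cleaved and scrambled by the Lewis acid.
Fallback (sets out from 13, returns at 17): the chain is grown downward by orthogonal activation. Compound 13 is treated with phenylmethanethiol and BF3·OEt2 to give the 4β-benzylsulfanyl analogue of 13 F6. The C4–S bond of F6 is inert to hard Lewis acids, so F6 serves as the C8 nucleophile towards 16 (TMSOTf, CH2Cl2, −78 °C) and gives the upper dimer [8-bromo-penta-O-benzyl-epigallocatechin]-(4β→8)-[4β-benzylsulfanyl-penta-O-benzyl-epigallocatechin 3-O-(tri-O-benzylgallate)] F7. The thioether of F7 is then activated with thiophilic AgBF4 in the presence of excess 10, whose C8 attacks the galloyl-shielded cation from the β face to give 17.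

**Further compounds**
F1 | step 2 | rac-(1,3-dithian-2-yl)[3,4,5-tris(benzyloxy)phenyl]methanol | OC(C1SCCCS1)c1cc(OCc9ccccc9)c(OCc9ccccc9)c(OCc9ccccc9)c1
F2 | step 2 | rac-[2-(2,4,6-trifluorobenzyl)-1,3-dithian-2-yl][3,4,5-tris(benzyloxy)phenyl]methanol | OC(c1cc(OCc9ccccc9)c(OCc9ccccc9)c(OCc9ccccc9)c1)C1(Cc2c(F)cc(F)cc2F)SCCCS1
F3 | step 5 | (2S,3S)-5,7-bis(benzyloxy)-2-[3,4,5-tris(benzyloxy)phenyl]chroman-3-ol | O[C@H]1Cc2c(OCc9ccccc9)cc(OCc9ccccc9)cc2O[C@H]1c1cc(OCc9ccccc9)c(OCc9ccccc9)c(OCc9ccccc9)c1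
F4 | step 5 | (S)-O-methylmandelate of 10 | O=C(O[C@@H]1Cc2c(OCc9ccccc9)cc(OCc9ccccc9)cc2O[C@@H]1c1cc(OCc9ccccc9)c(OCc9ccccc9)c(OCc9ccccc9)c1)[C@@H](OC)c1ccccc1
F5 | step 5 | (S)-O-methylmandelate of the mirror-image alcohol F3 | O=C(O[C@H]1Cc2c(OCc9ccccc9)cc(OCc9ccccc9)cc2O[C@H]1c1cc(OCc9ccccc9)c(OCc9ccccc9)c(OCc9ccccc9)c1)[C@@H](OC)c1ccccc1
F6 | step 11 | 4β-benzylsulfanyl analogue of 13 | O=C(O[C@@H]1[C@@H](SCc9ccccc9)c2c(OCc9ccccc9)cc(OCc9ccccc9)cc2O[C@@H]1c1cc(OCc9ccccc9)c(OCc9ccccc9)c(OCc9ccccc9)c1)c1cc(OCc9ccccc9)c(OCc9ccccc9)c(OCc9ccccc9)c1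
F7 | step 11 | [8-bromo-penta-O-benzyl-epigallocatechin]-(4β→8)-[4β-benzylsulfanyl-penta-O-benzyl-epigallocatechin 3-O-(tri-O-benzylgallate)] | O=C(O[C@@H]1[C@@H](SCc9ccccc9)c2c(OCc9ccccc9)cc(OCc9ccccc9)c([C@H]3c4c(OCc9ccccc9)cc(OCc9ccccc9)c(Br)c4O[C@H](c4cc(OCc9ccccc9)c(OCc9ccccc9)c(OCc9ccccc9)c4)[C@@H]3O)c2O[C@@H]1c1cc(OCc9ccccc9)c(OCc9ccccc9)c(OCc9ccccc9)c1)c1cc(OCc9ccccc9)c(OCc9ccccc9)c(OCc9ccccc9)c1
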